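**Strategy.** The bicyclo[3.3.1]nonane core is disconnected at the C1–C8 bond. The cyclohexanone ring C1–C8–C7–C6–C5–C9 is grown from a cyclopentane C5–C6–C7–C8–C9 by one-carbon ring expansion, which exploits the 1,3-relationship of the C9 and C2 oxygens across bridgehead C1. The precursor is a cis-fused cyclopentanol–methoxycyclohexenone, made by diketene annulation of an enantiopure cyclopentanone whose C7 centre comes from an Ireland–Claisen chirality transfer. PhI(OAc)2/KOH oxidises C1 and the C9 alkoxide pushes C8 from C9 to C1, giving the bridged dione with its C9 ketone in one operation. Bridgehead prenylation, C3 aroylation and deprotection complete the route.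

Key step: step 10

Remark: atom labels follow the PPAP convention throughout, also for early intermediates (C1, C5 bridgeheads; C2–C4 β-diketone, aroyl on C3; C6 CH2; C7 geranyl-bearing CH; C8 CMe2; C9 bridging C=O). Geranyl = (2E)-3,7-dimethylocta-2,6-dien-1-yl, prenyl = 3-methylbut-2-en-1-yl. The target is drawn as one of its rapidly equilibrating enol tautomers.

Step 1
Reactants: 1 (S)-but-3-yn-2-ol; 2 geranyl bromide
Product: 3 (2S,6E)-7,11-dimethyldodeca-6,10-dien-3-yn-2-ol
Conditions: CuI (10 mol %), n-Bu4NI (10 mol %), K2CO3, DMF, rt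
Reagents that add atoms: none
Why: Copper-acetylide coupling of a terminal alkyne with a primary allylic bromide should join the fragments at the α-carbon of geranyl bromide with retention of the E-olefin, and the carbinol stereocentre of 1 is not touched.

Step 2
Reactants: 3 (2S,6E)-7,11-dimethyldodeca-6,10-dien-3-yn-2-ol
Product: 4 (2S,3E,6E)-7,11-dimethyldodeca-3,6,10-trien-2-ol
Conditions: Red-Al, THF, 0 °C → rt; aq. Rochelle salt
Reagents that add atoms: none
Why: Hydroxyl-directed trans-hydroalumination of the propargylic alcohol should give only the (E)-allylic alcohol, leaving the isolated trisubstituted olefins and the stereocentre intact.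

Step 3
Reactants: 4 (2S,3E,6E)-7,11-dimethyldodeca-3,6,10-trien-2-ol; 5 isobutyryl chloride
Product: 6 (2S,3E,6E)-7,11-dimethyldodeca-3,6,10-trien-2-yl 2-methylpropanoate
Conditions: pyridine, DMAP (cat.), CH2Cl2, 0 °C
Reagents that add atoms: none
Why: DMAP-catalysed O-acylation of a secondary alcohol proceeds with retention at the carbinol carbon.

Step 4
Reactants: 6 (2S,3E,6E)-7,11-dimethyldodeca-3,6,10-trien-2-yl 2-methylpropanoate
Product: 9 (3R,5E)-2,2,6,10-tetramethyl-3-[(1E)-prop-1-en-1-yl]undeca-5,9-dienoic acid, via silyl ketene acetal 7 (not isolated), via trimethylsilyl ester 8 (not isolated)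
Conditions: LDA, THF, −78 °C; TMSCl, Et3N; −78 → 60 °C; then 1 M HCl
Reagents that add atoms: none
Why: Ireland–Claisen rearrangement through a chair transition state with the carbinol methyl equatorial should transfer the (S) carbinol chirality suprafacially to the new (R) centre (C7), form the C7–C8 bond next to the gem-dimethyl carbon and leave an (E)-propenyl group; the symmetric Me2C= ketene acetal removes any enolate-geometry issue.

Step 5
Reactants: 9 (3R,5E)-2,2,6,10-tetramethyl-3-[(1E)-prop-1-en-1-yl]undeca-5,9-dienoic acid; 10 tributyl(vinyl)stannane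
Product: 12 (5R,7E)-4,4,8,12-tetramethyl-5-[(1E)-prop-1-en-1-yl]trideca-1,7,11-trien-3-one, via acid chloride 11 (not isolated)
Conditions: (COCl)2, DMF (cat.), CH2Cl2, 0 °C → rt, concentrate; then 10, Pd(PPh3)4 (cat.), THF, 60 °C
Reagents that add atoms: none
Why: Acid chloride formation followed by Stille acylation with the vinylstannane should give the vinyl ketone without touching the α-quaternary carbon, the stereocentre or the olefins.

Step 6
Reactants: 12 (5R,7E)-4,4,8,12-tetramethyl-5-[(1E)-prop-1-en-1-yl]trideca-1,7,11-trien-3-one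
Product: 13 (4R)-4-geranyl-5,5-dimethylcyclopent-2-en-1-one
Conditions: Grubbs second-generation catalyst (5 mol %), CH2Cl2, 40 °C
Reagents that add atoms: none
Why: Ring-closing metathesis between the enone vinyl group and the 1,2-disubstituted propenyl olefin (five-membered ring, gem-dimethyl assisted) should outpace any reaction of the trisubstituted geranyl olefins and expel propene.

Step 7
Reactants: 13 (4R)-4-geranyl-5,5-dimethylcyclopent-2-en-1-one; 14 prenyl bromide
Product: 16 (3R)-3-geranyl-2,2-dimethyl-5-prenylcyclopentan-1-one (C5 epimers), via lithium enolate 15 (not isolated)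
Conditions: Li (2.2 equiv), NH3(l)–THF, t-BuOH (1.0 equiv), −78 °C; then 14, −78 → −33 °C; NH4Cl
Reagents that add atoms: none
Why: Dissolving-metal reduction of the enone gives the regiodefined lithium enolate, which is C-alkylated by prenyl bromide (Stork reductive alkylation); isolated olefins are inert to Li/NH3, and the C5 configuration is irrelevant because C5 is enolised again in step 8.

Step 8
Reactants: 16 (3R)-3-geranyl-2,2-dimethyl-5-prenylcyclopentan-1-one; 17 diketene
Product: 20 cis-fused (7R)-9-hydroxy-2,4-diketone (7-geranyl-9-hydroxy-8,8-dimethyl-5-prenyl-hexahydroindane-2,4-dione in PPAP labels), via lithium enolate 18 (not isolated), via acetoacetyl enolate 19 (not isolated)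
Conditions: LiTMP (1.1 equiv), THF, −78 °C; 17, −78 °C; then LiTMP (1.1 equiv), −78 → 0 °C; aq. NH4Cl
Reagents that add atoms: none
Why: Diketene C-acylates the only possible enolate (C8 is quaternary) on the face anti to the C7 geranyl group, which sets quaternary C5, and the terminal methyl-ketone enolate so released closes the six-membered ring by intramolecular aldol addition to the C9 ketone, the short tether enforcing cis ring fusion.

Step 9
Reactants: 20 cis-fused 9-hydroxy-2,4-diketone
Product: 21 cis-fused 9-hydroxy-2-methoxy-enone (C2 methyl enol ether of 20, C4 ketone retained)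
Conditions: HC(OMe)3, MeOH, CSA (cat.), rt
Reagents that add atoms: trimethyl orthoformate, COC(OC)OC
Why: Acid-catalysed enol etherification of the cyclic 1,3-diketone under thermodynamic control should place the methoxy group on C2, remote from quaternary C5, and leave the tertiary C9 alcohol free.

Step 10
Reactants: 21 cis-fused 9-hydroxy-2-methoxy-enone
Product: 23 (7R)-7-exo-geranyl-2-methoxy-8,8-dimethyl-5-prenylbicyclo[3.3.1]non-2-ene-4,9-dione (PPAP labels; H on bridgehead C1), via γ-iodanyl ketone 22 (not isolated)
Conditions: PhI(OAc)2 (1.3 equiv), KOH (4 equiv), MeOH, −10 °C → rt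
Reagents that add atoms: none
Why: KOH/MeOH ionises the C9–OH and reversibly removes a C1–H (γ-position of the vinylogous ester and β-carbon of the C2 enol ether, hence the nucleophilic terminus of the dienolate), PhI(OMe)2 formed in situ is captured there to give the γ-iodanyl ketone 22 (capture at C3 and SN2′ collapse would converge on the same product), and the C9 alkoxide then drives a semipinacol 1,2-shift of C8 from C9 to C1 with reductive loss of iodobenzene, so that C9 becomes the bridging ketone. The closest known reaction type is the hypervalent-iodine α-oxidation of ketones in KOH/MeOH, diverted into an oxidative semipinacol ring expansion of a fused β-hydroxy ketone to a bridged 1,3-diketone. The ring C1–C8–C7–C6–C5–C9 is not closed by a cyclisation but by one-carbon expansion of the cyclopentane C5–C6–C7–C8–C9 (C1 is inserted into the C8–C9 bond by a 1,2-alkyl shift), which at the same time converts the fused bicyclo[4.3.0] skeleton into the bridged bicyclo[3.3.1] skeleton. The only new stereocentre, bridgehead C1, is fixed by the bicyclic framework because C8 migrates suprafacially across the C9–C1 bond, while C5 and C7 are not touched, so the cis relationship of geranyl and prenyl in 21 becomes the exo (equatorial) C7 geranyl of the target. The step needs C8, and not C5 or the alkoxide oxygen, to attack C1: C8 is an electron-rich tertiary alkyl group that can stand antiperiplanar to the C1–I bond when it is axial on the cyclohexenone ring, whereas C5 is an electron-poor α-keto carbon lying in the ring plane, and the basic methanolic medium keeps iodine(III) from attacking the prenyl and geranyl olefins.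

Step 11
Reactants: 23 (7R)-7-exo-geranyl-2-methoxy-8,8-dimethyl-5-prenylbicyclo[3.3.1]non-2-ene-4,9-dione; 14 prenyl bromide
Product: 25 (7R)-7-exo-geranyl-2-methoxy-8,8-dimethyl-1,5-diprenylbicyclo[3.3.1]non-2-ene-4,9-dione, via bridgehead lithium species 24 (not isolated)
Conditions: LiTMP (1.5 equiv), THF, −78 → −40 °C; then 14 (3 equiv), −78 → −20 °C
Reagents that add atoms: none
Why: Bridgehead lithiation–alkylation of a bicyclo[3.3.1]nonane-2,4,9-trione enol ether: C1–H is acidified by the C9 ketone and the adjacent vinylogous ester, the exo-directed carbanion is alkylated by prenyl bromide in the only geometry the bridgehead allows, and any C3-lithiated material does not allylate without copper and returns as 23 on quench.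

Step 12
Reactants: 26 3,4-dihydroxybenzoic acid
Product: 27 tert-butyldimethylsilyl 3,4-bis(tert-butyldimethylsilyloxy)benzoate
Conditions: TBSCl (3.3 equiv), imidazole, DMF, rt
Reagents that add atoms: tert-butyldimethylsilyl chloride, CC(C)(C)[Si](C)(C)Cl
Why: Exhaustive silylation of both phenols and the carboxylic acid with TBSCl/imidazole is routine.

Step 13
Reactants: 27 tert-butyldimethylsilyl 3,4-bis(tert-butyldimethylsilyloxy)benzoate
Product: 28 3,4-bis(tert-butyldimethylsilyloxy)benzoyl chloride
Conditions: (COCl)2, DMF (cat.), CH2Cl2, 0 °C → rt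
Reagents that add atoms: oxalyl chloride, ClC(=O)C(Cl)=O
Why: Silyl esters are converted directly into acid chlorides by the Vilsmeier reagent under neutral conditions, so the aryl silyl ethers survive.

Step 14
Reactants: 25 (7R)-7-exo-geranyl-2-methoxy-8,8-dimethyl-1,5-diprenylbicyclo[3.3.1]non-2-ene-4,9-dione; 28 3,4-bis(tert-butyldimethylsilyloxy)benzoyl chloride
Product: 30 3-[3,4-bis(tert-butyldimethylsilyloxy)benzoyl] derivative of 25, via C3 vinyllithium 29 (not isolated)
Conditions: LiTMP (1.5 equiv), THF, −78 °C; then 28, −78 → 0 °C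
Reagents that add atoms: none
Why: With both bridgeheads quaternary, the only acidic site is the vinylic C3–H of the β-methoxy enone, and its LiTMP-derived vinyllithium is C-acylated by the aroyl chloride (C3 lithiation–acylation of PPAP enol ethers).

Step 15
Reactants: 30 3-[3,4-bis(tert-butyldimethylsilyloxy)benzoyl] derivative of 25
Product: 31 oblongifolin B
Conditions: LiOH·H2O, 1,4-dioxane–H2O (degassed, argon), 90 °C; then cold 1 M HCl to pH 3
Reagents that add atoms: lithium hydroxide, [Li+].[OH-]
Why: Hydroxide cleaves the vinylogous methyl ester by addition–elimination and both aryl silyl ethers by attack at silicon, releasing the enolised β-triketone and the catechol without strong acid that would cyclise the prenyl groups; no stereocentre is epimerisable.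

**Compound list**

1 | (S)-but-3-yn-2-ol | C[C@H](O)C#C | starting material
2 | geranyl bromide, (2E)-1-bromo-3,7-dimethylocta-2,6-diene | CC(C)=CCC/C(C)=C/CBr | starting material
3 | (2S,6E)-7,11-dimethyldodeca-6,10-dien-3-yn-2-ol | C[C@H](O)C#CC/C=C(\C)CCC=C(C)C | intermediate
4 | (2S,3E,6E)-7,11-dimethyldodeca-3,6,10-trien-2-ol | C[C@H](O)/C=C/C/C=C(\C)CCC=C(C)C | intermediate
5 | isobutyryl chloride | CC(C)C(Cl)=O | starting material
6 | (2S,3E,6E)-7,11-dimethyldodeca-3,6,10-trien-2-yl 2-methylpropanoate | C[C@H](OC(=O)C(C)C)/C=C/C/C=C(\C)CCC=C(C)C | intermediate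
7 | trimethylsilyl ketene acetal of 6 (not isolated) | C[C@H](OC(O[Si](C)(C)C)=C(C)C)/C=C/C/C=C(\C)CCC=C(C)C | intermediate
8 | trimethylsilyl ester of 9 (not isolated) | CC(C)=CCC/C(C)=C/C[C@H](/C=C/C)C(C)(C)C(=O)O[Si](C)(C)C | intermediate
9 | (3R,5E)-2,2,6,10-tetramethyl-3-[(1E)-prop-1-en-1-yl]undeca-5,9-dienoic acid | CC(C)=CCC/C(C)=C/C[C@H](/C=C/C)C(C)(C)C(=O)O | intermediate
10 | tributyl(vinyl)stannane | C=C[Sn](CCCC)(CCCC)CCCC | starting material
11 | acid chloride of 9 (not isolated) | CC(C)=CCC/C(C)=C/C[C@H](/C=C/C)C(C)(C)C(Cl)=O | intermediate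
12 | (5R,7E)-4,4,8,12-tetramethyl-5-[(1E)-prop-1-en-1-yl]trideca-1,7,11-trien-3-one | CC(C)=CCC/C(C)=C/C[C@H](/C=C/C)C(C)(C)C(=O)C=C | intermediate
13 | (4R)-4-geranyl-5,5-dimethylcyclopent-2-en-1-one | CC(C)=CCC/C(C)=C/C[C@@H]1C=CC(=O)C1(C)C | intermediate
14 | prenyl bromide, 1-bromo-3-methylbut-2-ene | CC(C)=CCBr | starting material
15 | lithium (4R)-4-geranyl-5,5-dimethylcyclopent-1-en-1-olate (not isolated) | CC(C)=CCC/C(C)=C/C[C@@H]1CC=C([O-])C1(C)C.[Li+] | intermediate
16 | (3R)-3-geranyl-2,2-dimethyl-5-prenylcyclopentan-1-one, mixture of C5 epimers | CC(C)=CCC/C(C)=C/C[C@@H]1CC(CC=C(C)C)C(=O)C1(C)C | intermediate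
17 | diketene, 4-methylideneoxetan-2-one | C=C1CC(=O)O1 | starting material
18 | lithium (4R)-4-geranyl-5,5-dimethyl-2-prenylcyclopent-1-en-1-olate (not isolated) | CC(C)=CCC/C(C)=C/C[C@@H]1CC(CC=C(C)C)=C([O-])C1(C)C.[Li+] | intermediate
19 | terminal lithium enolate of the C5-acetoacetylated ketone, acetoacetyl group trans to geranyl (not isolated) | CC(C)=CCC/C(C)=C/C[C@@H]1C[C@@](CC=C(C)C)(C(=O)CC([O-])=C)C(=O)C1(C)C.[Li+] | intermediate
20 | cis-fused β-hydroxy diketone: cyclopentane C5–C6–C7–C8–C9 fused at C5–C9 to a cyclohexane-2,4-dione (C1–C4); 9-OH, 5-prenyl, (7R)-7-geranyl, 8,8-dimethyl; OH, prenyl and geranyl on the same face | CC(C)=CCC/C(C)=C/C[C@@H]1C[C@@]2(CC=C(C)C)C(=O)CC(=O)C[C@@]2(O)C1(C)C | intermediate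
21 | C2 methyl enol ether of 20 (C2–OMe, C3=C2, C4=O, C1H2), same configuration | CC(C)=CCC/C(C)=C/C[C@@H]1C[C@@]2(CC=C(C)C)C(=O)C=C(OC)C[C@@]2(O)C1(C)C | intermediate
22 | C1-[methoxy(phenyl)-λ3-iodanyl] derivative of 21 (not isolated) | CC(C)=CCC/C(C)=C/C[C@@H]1C[C@@]2(CC=C(C)C)C(=O)C=C(OC)C(I(OC)c3ccccc3)[C@@]2(O)C1(C)C | intermediate
23 | (7R)-7-exo-geranyl-2-methoxy-8,8-dimethyl-5-prenylbicyclo[3.3.1]non-2-ene-4,9-dione (PPAP labels; bridgehead C1 bears H; geranyl on the face of the cyclohexanone ring opposite the C2–C4 bridge) | CC(C)=CCC/C(C)=C/C[C@@H]1C[C@]2(CC=C(C)C)C(=O)[C@@H](C(OC)=CC2=O)C1(C)C | intermediate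
24 | C1 bridgehead lithio derivative of 23 (not isolated) | CC(C)=CCC/C(C)=C/C[C@@H]1C[C@]2(CC=C(C)C)C(=O)[C@@]([Li])(C(OC)=CC2=O)C1(C)C | intermediate
25 | (7R)-7-exo-geranyl-2-methoxy-8,8-dimethyl-1,5-diprenylbicyclo[3.3.1]non-2-ene-4,9-dione (PPAP labels) | CC(C)=CCC/C(C)=C/C[C@@H]1C[C@]2(CC=C(C)C)C(=O)[C@@](CC=C(C)C)(C(OC)=CC2=O)C1(C)C | intermediate
26 | 3,4-dihydroxybenzoic acid | OC(=O)c1ccc(O)c(O)c1 | starting material
27 | tert-butyldimethylsilyl 3,4-bis(tert-butyldimethylsilyloxy)benzoate | CC(C)(C)[Si](C)(C)OC(=O)c1ccc(O[Si](C)(C)C(C)(C)C)c(O[Si](C)(C)C(C)(C)C)c1 | intermediate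
28 | 3,4-bis(tert-butyldimethylsilyloxy)benzoyl chloride | ClC(=O)c1ccc(O[Si](C)(C)C(C)(C)C)c(O[Si](C)(C)C(C)(C)C)c1 | intermediate
29 | C3 vinyllithium derivative of 25 (not isolated) | CC(C)=CCC/C(C)=C/C[C@@H]1C[C@]2(CC=C(C)C)C(=O)[C@@](CC=C(C)C)(C(OC)=C([Li])C2=O)C1(C)C | intermediate
30 | 3-[3,4-bis(tert-butyldimethylsilyloxy)benzoyl] derivative of 25 | CC(C)=CCC/C(C)=C/C[C@@H]1C[C@]2(CC=C(C)C)C(=O)[C@@](CC=C(C)C)(C(OC)=C(C(=O)c3ccc(O[Si](C)(C)C(C)(C)C)c(O[Si](C)(C)C(C)(C)C)c3)C2=O)C1(C)C | intermediate
31 | oblongifolin B | CC(C)=CCC/C(C)=C/C[C@@H]1C[C@]2(CC=C(C)C)C(=O)[C@@](CC=C(C)C)(C(=O)C(C(=O)c3ccc(O)c(O)c3)=C2O)C1(C)C | target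

**Step count and risks**

Total step count: 15. Longest linear sequence: 13 steps (steps 1–11, 14, 15); steps 12 and 13 prepare the aroyl chloride.

The three steps most likely to fail:

Step 10 (key step). What may go wrong: iodine(III) may be captured at C3 and then intercepted by methoxide (α-methoxylation or ketal formation) instead of triggering the 1,2-shift; the C9 alkoxide may undergo retro-aldol ring opening; or the alkoxide oxygen may attack C1 to give an oxirane. Fallback: oxidation and shift are separated, starting from 21. Double silylation (LDA 2.2 equiv, TMSCl, THF, −78 °C) should give the bis(trimethylsilyl) dienol ether F1. NBS (THF, −78 °C) should brominate the nucleophilic diene terminus C1 in a vinylogous halogenation to give the γ-bromo enone silyl ether F2. Fluoride (TBAF, THF, 0 °C) or AgBF4 then frees the C9 alkoxide, which should displace bromide by the same 1,2-shift of C8 (halohydrin-type semipinacol), and the route is rejoined at 23.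

Step 11. What may go wrong: deprotonation may occur at vinylic C3 instead of the hindered bridgehead C1 next to the gem-dimethyl carbon, or the bridgehead carbanion may be alkylated too slowly. Fallback: the prenyl group is introduced before the skeleton is bridged, starting from 21. γ-Alkylation of the alkoxide–dienolate dianion of the vinylogous ester (LDA 2.2 equiv, THF–DMPU, −78 °C, then prenyl bromide) should give the C1-prenylated hydroxy enol ether F3; both C1 epimers are usable because C1 is planarised again. The PhI(OAc)2/KOH/MeOH ring expansion of step 10, now ending at a tertiary carbon, should then deliver the fully substituted bicycle directly, and the route is rejoined at 25.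

Step 8. What may go wrong: proton transfer within the acetoacetyl enolate may outrun aldol closure onto the hindered C9 ketone, so that only the open-chain triketone is formed; facial selectivity of the C-acylation may also be modest. Fallback: acylation and ring closure are separated, starting from 16. The same enolate acylation with diketene, quenched at −78 °C with acetic acid, should give the open-chain triketone F4. TMSOTf/Et3N (CH2Cl2, 0 °C) should convert it into the 1,3-bis(trimethylsilyloxy)diene F5. A TiCl4-mediated intramolecular Mukaiyama aldol addition of the diene terminus to the C9 ketone (CH2Cl2, −78 °C), followed by aqueous work-up, should give 20, where the route is rejoined.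

**Further compounds**

F1 | step 10 | bis(trimethylsilyl) dienol ether of 21 (C9–OTMS, C4–OTMS, diene C1=C2(OMe)–C3=C4) | CC(C)=CCC/C(C)=C/C[C@@H]1C[C@@]2(CC=C(C)C)C(O[Si](C)(C)C)=CC(OC)=C[C@@]2(O[Si](C)(C)C)C1(C)C
F2 | step 10 | C1-bromo derivative of 21 as its C9 trimethylsilyl ether | CC(C)=CCC/C(C)=C/C[C@@H]1C[C@@]2(CC=C(C)C)C(=O)C=C(OC)C(Br)[C@@]2(O[Si](C)(C)C)C1(C)C
F3 | step 11 | C1-prenyl derivative of 21 (C1 epimers) | CC(C)=CCC/C(C)=C/C[C@@H]1C[C@@]2(CC=C(C)C)C(=O)C=C(OC)C(CC=C(C)C)[C@@]2(O)C1(C)C
F4 | step 8 | open-chain triketone, (4R)-4-geranyl-5,5-dimethyl-2-(3-oxobutanoyl)-2-prenylcyclopentan-1-one, acyl group trans to geranyl | CC(C)=CCC/C(C)=C/C[C@@H]1C[C@@](CC=C(C)C)(C(=O)CC(C)=O)C(=O)C1(C)C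
F5 | step 8 | 1,3-bis(trimethylsilyloxy)buta-1,3-dienyl derivative of F4 | CC(C)=CCC/C(C)=C/C[C@@H]1C[C@@](CC=C(C)C)(C(O[Si](C)(C)C)=CC(O[Si](C)(C)C)=C)C(=O)C1(C)C
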